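I decide to leave this flask's clock aside and carry one number. The two steps that consume the substrates take partner and catalyst at the same concentrations, whatever the precatalyst has released and the added ligand has left free, so these factors cancel in the quotient of the two rates. Two rates remain, the loss of left-handed and of right-handed substrate, each per unit of its own concentration. Their ratio s, the selectivity factor, is the logarithm of the left-handed fraction remaining over that of the right-handed fraction remaining. I read it on the dawn run at 4.00 h, where left-handed substrate stands lower than in the autumn run, and get 5.81. This is a rough reading, since the right-handed loss of 3.8 percentage points is read to 1 point.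

| setting | spring | dawn | autumn | flask |
|---|---|---|---|---|
| left-handed substrate | 0.053 M | 0.053 M | 0.053 M | 0.053 M |
| right-handed substrate | 0.053 M | 0.053 M | 0.053 M | 0.053 M |
| partner | 0.028 M | 0.064 M | 0.0424 M | 0.0424 M |
| precatalyst | 1.1 mM | 1.1 mM | 1.1 mM | 1.1 mM |
| added ligand | 1.8 mM | 1.8 mM | 0.90 mM | 1.8 mM |
| remark | run made earlier | run made earlier | run made earlier |  |
| time |  |  |  | 5.0 h |

| run | time / h | left-handed substrate / % | right-handed substrate / % | left-handed product / % |
|---|---|---|---|---|
| spring | 1.00 | 49.8 | 49.1 | 0.7 |
| spring | 2.00 | 48.1 | 48.7 | 2.4 |
| spring | 3.00 | 45.8 | 50.8 | 4.5 |
| spring | 4.00 | 45.0 | 50.0 | 6.2 |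
| dawn | 0.333 | 49.7 | 50.9 | 0 |
| dawn | 0.667 | 48.6 | 52.1 | 1.7 |
| dawn | 1.50 | 45.8 | 51.4 | 3.3 |
| dawn | 4.00 | 31.6 | 46.2 | 20.9 |
| autumn | 1.00 | 47.6 | 49.4 | 2.3 |
| autumn | 2.00 | 45.1 | 50.8 | 4.0 |
| autumn | 3.00 | 41.7 | 48.8 | 8.3 |
| autumn | 4.00 | 36.6 | 47.5 | 13.6 |

(each reading ± 1 percentage point)

- catalyst is single-handed; left-handed substrate and right-handed substrate are mirror images of each other, charged as a racemate, each of them at the stated concentration
- steps under discussion: partner + catalyst + left-handed substrate -> catalyst + left-handed product; partner + catalyst + right-handed substrate -> catalyst + right-handed product; partner + precatalyst -> catalyst + spent reagent; catalyst + added ligand <-> idle complex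
- an excess is the difference of the two amounts in percent of their sum
- an excess is below zero if the other one leads

- part of the left-handed substrate and right-handed substrate charged together that has reacted at 5.0 h
- excess of left-handed product over right-handed product in the product at 5.0 h
- excess of right-handed substrate over left-handed substrate among what is left of the two at 5.0 h

At the start, the product excess is s less one over s plus one, which I reckon at 70.6% without any clock. This is a start value, not a value at the asked time. Since the charge is racemic, the substrate excess times the part unreacted equals the product excess times the part reacted.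

The forecast gives 20% reacted, a product excess of 70% and a substrate excess of 17.5%, on the ground that “Mass balances and the right-handed losses suggest s ≈ 6–8”. My reading lies just below that range.

The flask gives 16.9% reacted, a product excess of 73.4% and a substrate excess of 14.9%.

partner + catalyst + left-handed substrate → catalyst + left-handed product (k = 400 M⁻² min⁻¹); partner + catalyst + right-handed substrate → catalyst + right-handed product (k = 53.0 M⁻² min⁻¹); partner + precatalyst → catalyst + spent reagent (k = 0.0250 M⁻¹ min⁻¹); catalyst + added ligand ⇌ idle complex, settled at all times (K = 340 M⁻¹) With 71% of its left-handed substrate remaining, s puts the right-handed remainder at 94.2%, and the flask holds 96%. The neighbour charged with 0.17 M of partner has 68.7% reacted and a product excess of 42.3%. With 2.2% of its left-handed substrate remaining, s puts its right-handed remainder at 51.9%, and it holds 60%. The logarithms of the left-handed and right-handed substrate remaining in that neighbour give a ratio of 7.55, against 7.55 in the flask.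

All runs are simulated with made-up constants, and the scatter is random.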